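**Assumption:** the target SMILES has no stereocentre (it is the 2-hydroxyindole tautomer of the oxindol-3-yl form, whose C3–H is freely enolisable), so there is no enantiomer to control. The compound is treated as air-sensitive (oxidative decarboxylation), so the final step is done under anaerobic, neutral, reductive conditions.

## Retrosynthetic overview

1. Target 18 ⇐ global hydrogenolysis of acid 17 (one O-Bn, two N-Cbz).
2. 17 ⇐ pyrrole C3–oxindole C3 bond by a new carboxylate-directed Cp*Rh(III) C–H carbene insertion of acid 12 with 3-diazooxindole 16 (from isatin).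
3. 12 ⇐ Pinnick oxidation and N-Cbz protection of aldehyde 9 ⇐ Suzuki coupling of indol-3-yl boronate 7 with 5-bromopyrrole-2-carbaldehyde 8.
4. 7 ⇐ 5-benzyloxyindole 1 by C3 iodination, N-Cbz protection and Miyaura borylation.
5. No ring is built de novo: the indole, pyrrole and oxindole rings are purchased and joined indole–pyrrole first, pyrrole–oxindole second.

## Route

**Step 1**
Reactants: 1, 5-(benzyloxy)-1H-indole; 2, iodine
Product: 3, 5-(benzyloxy)-3-iodo-1H-indole
Conditions: I2 (1.05 eq), KOH (2.5 eq), DMF, rt, 1 h; aq. NaHSO3 work-up; used crude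
Reagents that add atoms: iodine, II
Why: Electrophilic aromatic iodination of an N–H indole is strongly C3-selective, and the benzyl ether is inert.

**Step 2**
Reactants: 3, 5-(benzyloxy)-3-iodo-1H-indole; 4, benzyl chloroformate
Product: 5, benzyl 5-(benzyloxy)-3-iodo-1H-indole-1-carboxylate
Conditions: NaH (1.2 eq), CbzCl (1.2 eq), THF, 0 °C
Reagents that add atoms: benzyl chloroformate, O=C(Cl)OCc1ccccc1
Why: N-acylation of the indolide anion gives the carbamate, which stabilises the 3-iodoindole and lowers indole nucleophilicity for later steps.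

**Step 3**
Reactants: 5, benzyl 5-(benzyloxy)-3-iodo-1H-indole-1-carboxylate; 6, bis(pinacolato)diboron
Product: 7, benzyl 5-(benzyloxy)-3-(4,4,5,5-tetramethyl-1,3,2-dioxaborolan-2-yl)-1H-indole-1-carboxylate
Conditions: Pd(dppf)Cl2 (5 mol%), B2pin2 (1.3 eq), KOAc (3 eq), dioxane, 80 °C
Reagents that add atoms: bis(pinacolato)diboron, CC1(C)OB(OC1(C)C)B1OC(C)(C)C(C)(C)O1
Why: Miyaura borylation of an N-acyl 3-iodoindole; KOAc is too weak a base to cleave the carbamate.

**Step 4**
Reactants: 7, the indol-3-yl boronate; 8, 5-bromo-1H-pyrrole-2-carbaldehyde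
Product: 9, benzyl 5-(benzyloxy)-3-(5-formyl-1H-pyrrol-2-yl)-1H-indole-1-carboxylate
Conditions: XPhos Pd G3 (3 mol%), K3PO4 (2 eq), THF/H2O (10:1), 45 °C, Ar
Reagents that add atoms: 5-bromo-1H-pyrrole-2-carbaldehyde, O=Cc1ccc(Br)[nH]1
Why: Suzuki–Miyaura coupling with a fast precatalyst at low temperature, so that C–C coupling outruns carbamate hydrolysis and protodeboronation; the aldehyde and free pyrrole N–H are tolerated.

**Step 5**
Reactants: 9, the N–H pyrrole aldehyde; 4, benzyl chloroformate
Product: 10, benzyl 5-(benzyloxy)-3-{1-[(benzyloxy)carbonyl]-5-formyl-1H-pyrrol-2-yl}-1H-indole-1-carboxylate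
Conditions: NaH (1.3 eq), CbzCl (1.4 eq), THF, 0 °C
Reagents that add atoms: benzyl chloroformate, O=C(Cl)OCc1ccccc1
Why: N-acylation of the acidic 2-formylpyrrole N–H; the aldehyde is non-enolisable, and any indole nitrogen that lost Cbz in step 4 is re-protected here, so the material converges on 10.

**Step 6**
Reactants: 10, the bis-Cbz aldehyde; 11, sodium chlorite
Product: 12, 1-[(benzyloxy)carbonyl]-5-{5-(benzyloxy)-1-[(benzyloxy)carbonyl]-1H-indol-3-yl}-1H-pyrrole-2-carboxylic acid
Conditions: NaClO2, NaH2PO4, 2-methyl-2-butene, t-BuOH/THF/H2O, 0 °C to rt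
Reagents that add atoms: sodium chlorite, [Na+].[O-]Cl=O
Why: Pinnick oxidation at pH 3–4 converts the aldehyde to the acid without base, so both carbamates survive, and the scavenger plus the two N-acyl groups protect the rings from HOCl chlorination.

**Step 7**
Reactants: 13, isatin; 14, p-toluenesulfonyl hydrazide
Product: 15, isatin 3-(p-tosylhydrazone) (Z, N–H hydrogen-bonded to the C2 carbonyl)
Conditions: MeOH, 60 °C
Reagents that add atoms: p-toluenesulfonyl hydrazide, Cc1ccc(cc1)S(=O)(=O)NN
Why: Hydrazone condensation occurs selectively at the ketone-like C3 carbonyl of isatin, not at the lactam carbonyl.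

**Step 8**
Reactants: 15, isatin 3-tosylhydrazone
Product: 16, 3-diazoindolin-2-one (3-diazooxindole)
Conditions: 0.2 M aq. NaOH, rt; extract, recrystallise
Reagents that add atoms: none
Why: Bamford–Stevens-type base-induced loss of p-toluenesulfinate gives the amide-stabilised diazo compound, which is isolable.

**Step 9**
Reactants: 12, the bis-Cbz pyrrole-2-carboxylic acid; 16, 3-diazooxindole
Product: 17, 1-[(benzyloxy)carbonyl]-5-{5-(benzyloxy)-1-[(benzyloxy)carbonyl]-1H-indol-3-yl}-3-(2-oxoindolin-3-yl)-1H-pyrrole-2-carboxylic acid (oxindole C3–H racemic and labile; tautomer of the 2-hydroxyindole form)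
Conditions: [Cp*Rh(MeCN)3](SbF6)2 (5 mol%), NaOAc (20 mol%), 16 (1.3 eq, slow addition), DCE, 40 °C, Ar
Reagents that add atoms: 3-diazoindolin-2-one, [N-]=[N+]=C1C(=O)Nc2ccccc12
Why: Proposed new method: carboxylate-directed, redox-neutral Cp*Rh(III) C3–H carbene insertion on a pyrrole-2-carboxylic acid — the κO-carboxylate directs acetate-assisted metalation of the only ortho C–H (pyrrole C3, otherwise less reactive than C4) to a five-membered rhodacycle, the diazooxindole loses N2 to give a Rh carbene, migratory insertion forms the pyrrole C3–oxindole C3 bond, and protonation of the Rh oxindole enolate by the acid turns the catalyst over; the closest known reactions are Cp*Rh(III) directed C–H alkylation of arenes with diazo compounds and carboxylate-directed Rh(III) C–H annulation of heteroaryl acids with alkynes, and the free-CO2H-directed pyrrole C3–H/diazooxindole combination has not been shown; no stereocentre is retained.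

**Step 10**
Reactants: 17, the protected coupling product
Product: 18, 5-(5-hydroxy-1H-indol-3-yl)-3-(2-hydroxy-1H-indol-3-yl)-1H-pyrrole-2-carboxylic acid (target, drawn as the 2-hydroxyindole tautomer)
Conditions: H2 (1 atm), 10% Pd/C, degassed THF/MeOH, rt; filter and concentrate under Ar, store cold in the dark
Reagents that add atoms: none
Why: Global hydrogenolysis removes the benzyl ether and both N-Cbz groups (the N-carboxy azoles lose CO2 spontaneously) under neutral, oxygen-free conditions that avoid acid-promoted decarboxylation and aerobic oxidation.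

## Compound list

1 | 5-(benzyloxy)-1H-indole | C(Oc1ccc2[nH]ccc2c1)c1ccccc1 | starting material
2 | iodine | II | starting material
3 | 5-(benzyloxy)-3-iodo-1H-indole | Ic1c[nH]c2ccc(OCc3ccccc3)cc12 | intermediate
4 | benzyl chloroformate | O=C(Cl)OCc1ccccc1 | starting material
5 | benzyl 5-(benzyloxy)-3-iodo-1H-indole-1-carboxylate | O=C(OCc1ccccc1)n1cc(I)c2cc(OCc3ccccc3)ccc21 | intermediate
6 | bis(pinacolato)diboron | CC1(C)OB(OC1(C)C)B1OC(C)(C)C(C)(C)O1 | starting material
7 | benzyl 5-(benzyloxy)-3-(4,4,5,5-tetramethyl-1,3,2-dioxaborolan-2-yl)-1H-indole-1-carboxylate | O=C(OCc1ccccc1)n1cc(B2OC(C)(C)C(C)(C)O2)c2cc(OCc3ccccc3)ccc21 | intermediate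
8 | 5-bromo-1H-pyrrole-2-carbaldehyde | O=Cc1ccc(Br)[nH]1 | starting material
9 | benzyl 5-(benzyloxy)-3-(5-formyl-1H-pyrrol-2-yl)-1H-indole-1-carboxylate | O=Cc1ccc(-c2cn(C(=O)OCc3ccccc3)c3ccc(OCc4ccccc4)cc23)[nH]1 | intermediate
10 | benzyl 5-(benzyloxy)-3-{1-[(benzyloxy)carbonyl]-5-formyl-1H-pyrrol-2-yl}-1H-indole-1-carboxylate | O=Cc1ccc(-c2cn(C(=O)OCc3ccccc3)c3ccc(OCc4ccccc4)cc23)n1C(=O)OCc1ccccc1 | intermediate
11 | sodium chlorite | [Na+].[O-]Cl=O | starting material
12 | 1-[(benzyloxy)carbonyl]-5-{5-(benzyloxy)-1-[(benzyloxy)carbonyl]-1H-indol-3-yl}-1H-pyrrole-2-carboxylic acid | O=C(O)c1ccc(-c2cn(C(=O)OCc3ccccc3)c3ccc(OCc4ccccc4)cc23)n1C(=O)OCc1ccccc1 | intermediate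
13 | isatin | O=C1Nc2ccccc2C1=O | starting material
14 | p-toluenesulfonyl hydrazide | Cc1ccc(cc1)S(=O)(=O)NN | starting material
15 | isatin 3-(p-tosylhydrazone), Z | Cc1ccc(cc1)S(=O)(=O)N/N=C1\C(=O)Nc2ccccc12 | intermediate
16 | 3-diazoindolin-2-one | [N-]=[N+]=C1C(=O)Nc2ccccc12 | intermediate
17 | 1-[(benzyloxy)carbonyl]-5-{5-(benzyloxy)-1-[(benzyloxy)carbonyl]-1H-indol-3-yl}-3-(2-oxoindolin-3-yl)-1H-pyrrole-2-carboxylic acid (C3 of oxindole racemic, labile) | O=C(O)c1c(C2C(=O)Nc3ccccc23)cc(-c2cn(C(=O)OCc3ccccc3)c3ccc(OCc4ccccc4)cc23)n1C(=O)OCc1ccccc1 | intermediate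
18 | 5-(5-hydroxy-1H-indol-3-yl)-3-(2-hydroxy-1H-indol-3-yl)-1H-pyrrole-2-carboxylic acid | O=C(O)c1[nH]c(-c2c[nH]c3ccc(O)cc23)cc1-c1c(O)[nH]c2ccccc12 | target

## Summary

Total step count: 10.
Longest linear sequence: 8 steps (steps 1, 2, 3, 4, 5, 6, 9, 10); steps 7–8 form a two-step side branch.

Three steps most likely to fail:

1. **Step 9 (proposed new C–H carbene insertion).** Risks are diazo dimerisation, O–H insertion into the acid, or weak direction by the carboxylate. Fallback with known chemistry: carry a C3 bromide from the start (a 3-bromo-1H-pyrrole-2-carboxylate benzyl ester, C5 Ir-borylation, Suzuki coupling with iodide 5, N-protection), then form the same bond by Pd/XPhos-catalysed α-arylation of oxindole with the 3-bromopyrrole, followed by the same global hydrogenolysis.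
2. **Step 4 (Suzuki coupling of the base-labile N-Cbz indol-3-yl boronate).** Risks are carbamate loss and protodeboronation. Fallback: drop cross-coupling and build the indole–pyrrole bond from unprotected 1 by POCl3-mediated Vilsmeier-type condensation with pyrrolidin-2-one, DDQ dehydrogenation to the 2-(indol-3-yl)pyrrole, and Vilsmeier formylation at the pyrrole α-position, then bis-Cbz protection to rejoin at 10.
3. **Step 10 (global hydrogenolysis and isolation of the air-sensitive acid).** Risks are incomplete cleavage and oxidative decarboxylation of the product. Fallback: a two-stage non-hydrogenolytic endgame — degassed K2CO3/MeOH methanolysis of both N-Cbz groups, then BCl3/pentamethylbenzene at −78 °C to cleave the aryl benzyl ether.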